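**Strategy.** Everything rests on reading the phenol oxygen, the two aryl carbons between it and C2, then C2, C1 and the cyclopropane carbon C6 (cis to the aryl ring on the bicyclo[3.1.0]hexane) as a masked six-membered lactone: C1–C2 is the C3=C4 alkene of a 4-methylcoumarin-3-carboxylate and C6 its carbonyl carbon. A single palladium–trimethylenemethane [3+2] cycloaddition across that tetrasubstituted alkene forms C2–C3 and C1–C5, closes the cyclopentane ring and sets the C2 quaternary stereocentre, with C1 following from the cis ring fusion. The precursor is a flat, doubly activated coumarin methyl ester made in one step; the exocyclic methylene left behind becomes the C4 ketone that later closes C5–C6.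

Key step: step 2

Remarks on the chemistry (assumptions):
- Locants C1–C6 are those of the bicyclo[3.1.0]hexane core of the target (C1 and C5 ring fusion, C2 aryl-bearing, C6 the cyclopropane CH2). Tricyclic lactones are numbered as cyclopenta[c]chromenes: C9b is the future C2, C3a the future C1, and the C4 carbonyl the future C6.
- The alkyl group of the C3 ester is treated as a spectator. A methyl ester is used because chloride dealkylates a methyl group far more readily than a larger alkyl group at this congested position. Acid-labile esters are avoided because acid would isomerise the exocyclic alkene.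
- Ligand L is a BINOL-derived phosphoramidite carrying a trans-2,5-di(2-naphthyl)pyrrolidine on phosphorus, used as one enantiomer. Which antipode delivers Si-face addition at coumarin C4 cannot be predicted and is to be fixed by a small-scale screen of both.

Step 1
Reactants: 1 1-(2-hydroxy-4-methylphenyl)ethan-1-one; 2 dimethyl malonate
Product: 4 methyl 4,7-dimethyl-2-oxo-2H-chromene-3-carboxylate, via alkylidene malonate 3 (not isolated)
Conditions: TiCl4 (2 equiv), pyridine (4 equiv), THF, 0 °C → rt, then 60 °C
Reagents that add atoms: none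
Why: Knoevenagel condensation driven by TiCl4/pyridine, which forces addition–dehydration even with an aryl methyl ketone, followed by lactonisation of the phenol onto the ester that is necessarily cis to the aryl group in 3; no stereocentre is formed.

Step 2
Reactants: 4 methyl 4,7-dimethyl-2-oxo-2H-chromene-3-carboxylate; 5 2-[(trimethylsilyl)methyl]prop-2-en-1-yl acetate
Product: 6 methyl (3aS,9bS)-7,9b-dimethyl-2-methylidene-4-oxo-1,2,3,9b-tetrahydrocyclopenta[c]chromene-3a(4H)-carboxylate (cis-fused)
Conditions: Pd(dba)2 (5 mol %), phosphoramidite L (10 mol %), 5 (2 equiv), toluene, 23 → 50 °C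
Reagents that add atoms: none
Why: Proposed new method: zerovalent palladium ionises the allyl acetate of 5 and the liberated acetate removes the silyl group, giving the zwitterionic trimethylenemethane–palladium complex, whose nucleophilic carbon adds in conjugate fashion to C4 of 4 (β to both the lactone and the ester carbonyl), after which the malonate-type enolate at C3 attacks a terminus of the tethered π-allylpalladium unit and releases the catalyst. The closest known reaction type is the palladium-catalysed trimethylenemethane [3+2] cycloaddition to coumarins, alkylidene malonates and related doubly activated alkenes, made enantioselective by BINOL-derived phosphoramidites; what is unproven is a tetrasubstituted acceptor that ends with two adjacent quaternary carbons. The single new ring, the cyclopentane, closes by intramolecular C-allylation (5-exo with respect to the departing palladium) after an intermolecular first bond. C9b (the future C2) is set under ligand control, the chiral pocket having to present the Si face of C4 to the incoming carbon, and C3a (the future C1) follows from the substrate, because the three-carbon tether can only reach the planar enolate on the face from which it hangs, which enforces the cis ring fusion. The step needs 1,4- rather than 1,2-addition, C- rather than O-allylation and addition rather than deprotonation of the C4 methyl group by the basic complex; the two geminal acceptors on C3, the small methyl ester and the seven-membered ring that O-closure would require secure the first two, and the proton transfer remains the main risk.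

Step 3
Reactants: 6 methyl (3aS,9bS)-7,9b-dimethyl-2-methylidene-4-oxo-1,2,3,9b-tetrahydrocyclopenta[c]chromene-3a(4H)-carboxylate
Product: 7 (3aS,9bR)-7,9b-dimethyl-2-methylidene-2,3,3a,9b-tetrahydrocyclopenta[c]chromen-4(1H)-one (cis-fused)
Conditions: LiCl (3 equiv), H2O (3 equiv), DMSO, 150 °C; aqueous NaH2PO4 work-up
Reagents that add atoms: none
Why: Krapcho dealkoxycarbonylation, in which chloride demethylates the ester by SN2 attack at the methyl carbon, the malonate-type carboxylate loses CO2 and the lactone enolate is protonated to the cis ring junction (the C3a configuration is erased again in step 4); the neutral medium leaves the exocyclic alkene in place, and a pathway through lactone opening, decarboxylation and relactonisation would converge on the same product.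

Step 4
Reactants: 7 (3aS,9bR)-7,9b-dimethyl-2-methylidene-2,3,3a,9b-tetrahydrocyclopenta[c]chromen-4(1H)-one
Product: 9 (3aS,9bS)-3a,7,9b-trimethyl-2-methylidene-2,3,3a,9b-tetrahydrocyclopenta[c]chromen-4(1H)-one, via lithium enolate 8 (not isolated)
Conditions: LiN(iPr)2 (1.1 equiv), THF, −78 °C; MeI, DMPU, −78 → −20 °C
Reagents that add atoms: iodomethane, CI
Why: Lactone enolate alkylation, in which methylation of the ring-fusion enolate can only deliver the cis-fused bicycle because a trans-fused cyclopentane on the flattened dihydrocoumarin ring is prohibitively strained, so the new C3a methyl lands cis to the C9b methyl and the lactone carbonyl (future C6) stays cis to the aryl group.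

Step 5
Reactants: 9 (3aS,9bS)-3a,7,9b-trimethyl-2-methylidene-2,3,3a,9b-tetrahydrocyclopenta[c]chromen-4(1H)-one
Product: 10 2-[(1R,2S)-2-(hydroxymethyl)-1,2-dimethyl-4-methylidenecyclopentyl]-5-methylphenol
Conditions: LiAlH4, THF, 0 °C → rt; Na2SO4·10H2O quench
Reagents that add atoms: none
Why: Hydride reduction of the aryl ester (lactone) to the primary alcohol and the phenol, which leaves the isolated 1,1-disubstituted alkene and both quaternary stereocentres untouched.

Step 6
Reactants: 10 2-[(1R,2S)-2-(hydroxymethyl)-1,2-dimethyl-4-methylidenecyclopentyl]-5-methylphenol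
Product: 12 [(1S,2R)-1,2-dimethyl-4-methylidene-2-(4-methyl-2-{[(4-methylphenyl)sulfonyl]oxy}phenyl)cyclopentyl]methyl 4-methylbenzenesulfonate, via aryl monotosylate 11 (not isolated)
Conditions: TsCl (2.6 equiv), Et3N, DMAP (cat.), CH2Cl2, 0 °C → rt
Reagents that add atoms: 4-methylbenzenesulfonyl chloride, Cc1ccc(cc1)S(Cl)(=O)=O
Why: Double sulfonylation, in which the phenol should react first (masking the oxygen that could otherwise displace the alkyl sulfonate to a chroman) and the neopentyl alcohol second under DMAP catalysis, giving a base-stable aryl sulfonate without α-hydrogens and a leaving group on the future C6 in one operation.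

Step 7
Reactants: 12 [(1S,2R)-1,2-dimethyl-4-methylidene-2-(4-methyl-2-{[(4-methylphenyl)sulfonyl]oxy}phenyl)cyclopentyl]methyl 4-methylbenzenesulfonate
Product: 14 [(1S,2R)-1,2-dimethyl-2-(4-methyl-2-{[(4-methylphenyl)sulfonyl]oxy}phenyl)-4-oxocyclopentyl]methyl 4-methylbenzenesulfonate, via spiro ozonide 13 (not isolated)
Conditions: O3, CH2Cl2, −78 °C; then PPh3, −78 °C → rt
Reagents that add atoms: ozone, [O-][O+]=O
Why: Ozonolysis with reductive work-up, in which ozone cleaves the only alkene to the C4 ketone while the electron-poor sulfonylated arenes are inert at −78 °C; no stereocentre is involved.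

Step 8
Reactants: 14 [(1S,2R)-1,2-dimethyl-2-(4-methyl-2-{[(4-methylphenyl)sulfonyl]oxy}phenyl)-4-oxocyclopentyl]methyl 4-methylbenzenesulfonate
Product: 15 2-[(1S,2R,5R)-1,2-dimethyl-4-oxobicyclo[3.1.0]hexan-2-yl]-5-methylphenyl 4-methylbenzenesulfonate
Conditions: KOtBu (1.1 equiv), tBuOH/THF, 0 °C → rt
Reagents that add atoms: none
Why: Intramolecular enolate alkylation (1,3-elimination to a cyclopropyl ketone), in which under equilibrating conditions the C5 enolate closes onto C6 by 3-exo-tet displacement far faster than the C3 enolate could close a four-membered ring, O-alkylation would require an anti-Bredt enol ether, and the new C5 stereocentre is dictated by C1 because the cyclopropane can only fuse cis on the face that carries C6.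

Step 9
Reactants: 15 2-[(1S,2R,5R)-1,2-dimethyl-4-oxobicyclo[3.1.0]hexan-2-yl]-5-methylphenyl 4-methylbenzenesulfonate
Product: 17 2-[(1S,2R,5R)-1,2-dimethylbicyclo[3.1.0]hexan-2-yl]-5-methylphenol, via hydrazone 16 (not isolated)
Conditions: N2H4·H2O, KOH, diethylene glycol, 130 °C then 195 °C; aqueous NH4Cl work-up
Reagents that add atoms: none
Why: Wolff–Kishner reduction in its one-pot high-temperature form, in which the hydrazone anion loses N2 to give the C4 methylene without opening the adjacent cyclopropane while hydroxide cleaves the aryl sulfonate in the same pot; C1 and C2 are quaternary and C5 is a cyclopropane ring-fusion carbon, so nothing can epimerise.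

Step 10
Reactants: 17 2-[(1S,2R,5R)-1,2-dimethylbicyclo[3.1.0]hexan-2-yl]-5-methylphenol
Product: 19 2,4-dibromo-6-[(1S,2R,5R)-1,2-dimethylbicyclo[3.1.0]hexan-2-yl]-3-methylphenol (target), via laurinterol 18 (not isolated)
Conditions: NBS (2.1 equiv), NaHCO3, MeCN, 0 °C, dark
Reagents that add atoms: N-bromosuccinimide, O=C1CCC(=O)N1Br
Why: Electrophilic aromatic bromination, in which the free phenol directs NBS first to its para position and then to the single free ortho position (the other ortho carbon carries the bicycle), while the buffered, acid-free medium avoids protonation of the aryl-substituted cyclopropane.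

**Compound list**

1 | 1-(2-hydroxy-4-methylphenyl)ethan-1-one | CC(=O)c1ccc(C)cc1O | starting material
2 | dimethyl malonate | COC(=O)CC(=O)OC | starting material
3 | dimethyl 2-[1-(2-hydroxy-4-methylphenyl)ethylidene]propanedioate | COC(=O)C(C(=O)OC)=C(C)c1ccc(C)cc1O | intermediate (not isolated)
4 | methyl 4,7-dimethyl-2-oxo-2H-chromene-3-carboxylate | COC(=O)C1=C(C)c2ccc(C)cc2OC1=O | intermediate
5 | 2-[(trimethylsilyl)methyl]prop-2-en-1-yl acetate | CC(=O)OCC(=C)C[Si](C)(C)C | starting material
6 | methyl (3aS,9bS)-7,9b-dimethyl-2-methylidene-4-oxo-1,2,3,9b-tetrahydrocyclopenta[c]chromene-3a(4H)-carboxylate, cis-fused | COC(=O)[C@]12CC(=C)C[C@@]1(C)c1ccc(C)cc1OC2=O | intermediate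
7 | (3aS,9bR)-7,9b-dimethyl-2-methylidene-2,3,3a,9b-tetrahydrocyclopenta[c]chromen-4(1H)-one, cis-fused | C=C1C[C@@]2(C)c3ccc(C)cc3OC(=O)[C@H]2C1 | intermediate
8 | lithium enolate of 7 (C3a=C4 enolate, C9b retained) | [Li+].[O-]C1=C2CC(=C)C[C@@]2(C)c2ccc(C)cc2O1 | intermediate (not isolated)
9 | (3aS,9bS)-3a,7,9b-trimethyl-2-methylidene-2,3,3a,9b-tetrahydrocyclopenta[c]chromen-4(1H)-one, cis-fused | C[C@]12CC(=C)C[C@@]1(C)c1ccc(C)cc1OC2=O | intermediate
10 | 2-[(1R,2S)-2-(hydroxymethyl)-1,2-dimethyl-4-methylidenecyclopentyl]-5-methylphenol | C[C@]1(CO)CC(=C)C[C@@]1(C)c1ccc(C)cc1O | intermediate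
11 | 2-[(1R,2S)-2-(hydroxymethyl)-1,2-dimethyl-4-methylidenecyclopentyl]-5-methylphenyl 4-methylbenzenesulfonate | C[C@]1(CO)CC(=C)C[C@@]1(C)c1ccc(C)cc1OS(=O)(=O)c1ccc(C)cc1 | intermediate (not isolated)
12 | [(1S,2R)-1,2-dimethyl-4-methylidene-2-(4-methyl-2-{[(4-methylphenyl)sulfonyl]oxy}phenyl)cyclopentyl]methyl 4-methylbenzenesulfonate | C[C@]1(COS(=O)(=O)c2ccc(C)cc2)CC(=C)C[C@@]1(C)c1ccc(C)cc1OS(=O)(=O)c1ccc(C)cc1 | intermediate
13 | spiro 1,2,4-trioxolane (secondary ozonide) of 12, spiro carbon unassigned | C[C@]1(COS(=O)(=O)c2ccc(C)cc2)CC2(OCOO2)C[C@@]1(C)c1ccc(C)cc1OS(=O)(=O)c1ccc(C)cc1 | intermediate (not isolated)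
14 | [(1S,2R)-1,2-dimethyl-2-(4-methyl-2-{[(4-methylphenyl)sulfonyl]oxy}phenyl)-4-oxocyclopentyl]methyl 4-methylbenzenesulfonate | C[C@]1(COS(=O)(=O)c2ccc(C)cc2)CC(=O)C[C@@]1(C)c1ccc(C)cc1OS(=O)(=O)c1ccc(C)cc1 | intermediate
15 | 2-[(1S,2R,5R)-1,2-dimethyl-4-oxobicyclo[3.1.0]hexan-2-yl]-5-methylphenyl 4-methylbenzenesulfonate | Cc1ccc([C@]2(C)CC(=O)[C@@H]3C[C@@]32C)c(OS(=O)(=O)c2ccc(C)cc2)c1 | intermediate
16 | hydrazone of 15 at C4 (C=N geometry unassigned) | Cc1ccc([C@]2(C)CC(=NN)[C@@H]3C[C@@]32C)c(OS(=O)(=O)c2ccc(C)cc2)c1 | intermediate (not isolated)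
17 | 2-[(1S,2R,5R)-1,2-dimethylbicyclo[3.1.0]hexan-2-yl]-5-methylphenol (debromolaurinterol) | Cc1ccc([C@]2(C)CC[C@@H]3C[C@@]32C)c(O)c1 | intermediate
18 | 4-bromo-2-[(1S,2R,5R)-1,2-dimethylbicyclo[3.1.0]hexan-2-yl]-5-methylphenol (laurinterol) | Cc1cc(O)c([C@]2(C)CC[C@@H]3C[C@@]32C)cc1Br | intermediate (not isolated)
19 | 2,4-dibromo-6-[(1S,2R,5R)-1,2-dimethylbicyclo[3.1.0]hexan-2-yl]-3-methylphenol | Cc1c(Br)cc([C@]2(C)CC[C@@H]3C[C@@]32C)c(O)c1Br | target

**Totals.** Total step count: 10. Longest linear sequence: 10 steps (from 1).

**Steps most likely to fail**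

1. Step 2. The basic trimethylenemethane complex may remove a proton from the C4 methyl group instead of adding to the hindered tetrasubstituted alkene, or the ligand may discriminate poorly between the two faces of C4. The fallback sets out from 4 and returns at 6, using only Lewis-acid and enolate chemistry. Hosomi–Sakurai conjugate addition of [2-(chloromethyl)prop-2-en-1-yl]trimethylsilane to 4 (TiCl4, CH2Cl2, −78 °C) should give racemic methyl 4-[2-(chloromethyl)prop-2-en-1-yl]-4,7-dimethyl-2-oxo-3,4-dihydro-2H-chromene-3-carboxylate F1. K2CO3 in acetone at reflux should then close the cyclopentane by intramolecular C-alkylation of the malonate-type carbon, giving racemic cis-fused methyl (3aRS,9bRS)-7,9b-dimethyl-2-methylidene-4-oxo-1,2,3,9b-tetrahydrocyclopenta[c]chromene-3a(4H)-carboxylate F2. Preparative chromatography on a cellulose tris(3,5-dimethylphenylcarbamate) phase would separate 6 from its antipode methyl (3aR,9bR)-7,9b-dimethyl-2-methylidene-4-oxo-1,2,3,9b-tetrahydrocyclopenta[c]chromene-3a(4H)-carboxylate F3, which is discarded.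

2. Step 9. Hydrazone formation may stall at the cyclopropane-conjugated ketone, or the hot alkaline medium may open the three-membered ring. The fallback sets out from 15 and returns at 17, replacing carbonyl reduction by enol triflate reduction. KN(SiMe3)2 and N-phenylbis(trifluoromethanesulfonimide) in THF at −78 °C should give the enol triflate 2-[(1S,2R,5R)-1,2-dimethyl-4-(trifluoromethylsulfonyloxy)bicyclo[3.1.0]hex-3-en-2-yl]-5-methylphenyl 4-methylbenzenesulfonate F4, since only C3 can enolise next to a cyclopropane ring-fusion carbon. Formate reduction (Pd(OAc)2, PPh3, Bu3N, HCO2H, DMF, 60 °C) should give the alkene 2-[(1S,2R,5S)-1,2-dimethylbicyclo[3.1.0]hex-3-en-2-yl]-5-methylphenyl 4-methylbenzenesulfonate F5. Diimide (2-nitrobenzenesulfonohydrazide, Et3N) should saturate it without touching the cyclopropane, giving 2-[(1S,2R,5R)-1,2-dimethylbicyclo[3.1.0]hexan-2-yl]-5-methylphenyl 4-methylbenzenesulfonate F6. KOH in aqueous ethanol at reflux would then free the phenol 17.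

3. Step 1. The ketone carbonyl may resist intermolecular attack by the malonate, with reversible addition and slow dehydration stalling the condensation. The fallback sets out from 1 and returns at 4, making the C=C bond by ring closure instead. O-Acylation of 1 with methyl 3-chloro-3-oxopropanoate (Et3N, CH2Cl2, 0 °C) should give 2-acetyl-5-methylphenyl methyl propanedioate F7. Intramolecular Knoevenagel condensation (piperidine and AcOH, both catalytic, toluene, reflux with water removal) should then close the six-membered ring to 4.

**Further compounds**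

F1 | step 2 | methyl 4-[2-(chloromethyl)prop-2-en-1-yl]-4,7-dimethyl-2-oxo-3,4-dihydro-2H-chromene-3-carboxylate (racemic, C3 epimers) | COC(=O)C1C(=O)Oc2cc(C)ccc2C1(C)CC(=C)CCl
F2 | step 2 | racemic cis-fused methyl (3aRS,9bRS)-7,9b-dimethyl-2-methylidene-4-oxo-1,2,3,9b-tetrahydrocyclopenta[c]chromene-3a(4H)-carboxylate | COC(=O)C12CC(=C)CC1(C)c1ccc(C)cc1OC2=O
F3 | step 2 | methyl (3aR,9bR)-7,9b-dimethyl-2-methylidene-4-oxo-1,2,3,9b-tetrahydrocyclopenta[c]chromene-3a(4H)-carboxylate (antipode of 6) | COC(=O)[C@@]12CC(=C)C[C@]1(C)c1ccc(C)cc1OC2=O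
F4 | step 9 | 2-[(1S,2R,5R)-1,2-dimethyl-4-(trifluoromethylsulfonyloxy)bicyclo[3.1.0]hex-3-en-2-yl]-5-methylphenyl 4-methylbenzenesulfonate | Cc1ccc([C@]2(C)C=C(OS(=O)(=O)C(F)(F)F)[C@@H]3C[C@@]32C)c(OS(=O)(=O)c2ccc(C)cc2)c1
F5 | step 9 | 2-[(1S,2R,5S)-1,2-dimethylbicyclo[3.1.0]hex-3-en-2-yl]-5-methylphenyl 4-methylbenzenesulfonate | Cc1ccc([C@]2(C)C=C[C@@H]3C[C@@]32C)c(OS(=O)(=O)c2ccc(C)cc2)c1
F6 | step 9 | 2-[(1S,2R,5R)-1,2-dimethylbicyclo[3.1.0]hexan-2-yl]-5-methylphenyl 4-methylbenzenesulfonate | Cc1ccc([C@]2(C)CC[C@@H]3C[C@@]32C)c(OS(=O)(=O)c2ccc(C)cc2)c1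
F7 | step 1 | 2-acetyl-5-methylphenyl methyl propanedioate | COC(=O)CC(=O)Oc1cc(C)ccc1C(C)=O
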